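I decided to answer your request for a quick number with one time and no fit, a half-life read from the two earlier runs and carried to each flask.

all flasks: reagent 0.765 M
- zeta: substrate 0.26 M; temperature 61 °C; run made earlier
- delta: substrate 1 M; temperature 86 °C; run made earlier
- birch: substrate 0.51 M; temperature 65 °C; time 15 min
- larch: substrate 0.51 M; temperature 50 °C; time 15 min
- oak: substrate 0.51 M; temperature 80 °C; time 15 min
- cedar: substrate 0.51 M; temperature 95 °C; time 15 min

- zeta (time / min: target / %): 0.667: 14.0; 2.00: 19.9; 3.00: 19.7; 5.00: 17.2; 8.00: 15.3; 10.0: 13.4; 12.0: 11.4
- delta (time / min: target / %): 0.250: 10.0; 0.667: 9.2; 1.00: 7.4; 2.00: 4.3; 3.00: 1.8; 4.00: 3.3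

(readings scatter by 1 percentage point)

* the flask with the highest amount of target, in percent of the substrate charged ("all alike" if they lie within 1.5 percentage points) (birch / larch / oak / cedar / all alike)
* final target, as a percentage of the substrate charged, in birch
* final target, as a percentage of the substrate charged, in larch
* final target, as a percentage of the substrate charged, in oak
* final target, as a percentage of the substrate charged, in cedar

- the earlier runs were read with a standard deviation of 1 percentage point
- steps thought possible: substrate + reagent <-> target; substrate + reagent -> isomer of the product; substrate + reagent -> second isomer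

In zeta the target reached its highest reading, 19.9%, by 2.00 min and then fell, and delta fell as well, so I read the fall as the loss of a pool, substrate and target together, leaking into the isomers. The steps put that leak in proportion to the reagent, which makes it pseudo-first-order while the reagent is held at its charge. Zeta fell from 19.7% to 11.4% between 3.00 min and 12.0 min, a rate of 0.0608 min⁻¹. Delta fell from 9.2% to 3.3% between 0.667 min and 4.00 min, a rate of 0.308 min⁻¹, and the pair gave me an activation energy of 64.7 kJ mol⁻¹, with the scatter of the readings in it.

At 50 °C this came to 25.2 min for the pool half-life, the time in which substrate and target together fall to half at the charged reagent, so after 15 min I expected 66.2% of the pool in larch. Fading the zeta peak reading by the same reckoning at each temperature, I committed to 13.2% in larch, 5.99% in birch, 0.817% in oak and 0.00785% in cedar, with larch the highest.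

The forecast named larch, with 5.5% in birch, 16% in larch, 0.8% in oak and 0.03% in cedar: “The coolest flask keeps the most target.”

The flasks gave 6.00% in birch, 18.9% in larch, 1.07% in oak and 0.107% in cedar, so larch holds most, and my larch number was low by 5.7 percentage points, while its pool stood at 66.3%.

    substrate + reagent ⇌ target (K = 0.701 M⁻¹, k = 0.00259 M⁻¹ s⁻¹, Ea = 68.0 kJ mol⁻¹, ΔH = −30.0 kJ mol⁻¹)
    substrate + reagent → isomer of the product (k = 6.33 × 10⁻⁵ M⁻¹ s⁻¹, Ea = 72.0 kJ mol⁻¹)
    substrate + reagent → second isomer (k = 9.94 × 10⁻⁴ M⁻¹ s⁻¹, Ea = 53.0 kJ mol⁻¹)
    (constants at 50 °C)

In larch, half of the turnover of the step to target was done by 1.01 min, while the slowest mode of the whole flask had a half-life of 23.6 min at the end, longer than the 15 min of the run and close to my 25.2 min.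

For the neighbour, larch with 0.31 M of reagent, the half-life scales to 62.2 min, which leaves 84.6% of the pool. The computed flask held 73.3% substrate and 9.92% target, 83.2% together.

Readings and results stem from a simulated flask on assumed constants; the scatter is artificial.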